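**Plan**

1. Retrosynthesis: first strip the seven benzyl-type ethers and invert C2 of both dihydrofuran rings (cis to trans). Then cut the C2–C3 bond of the dihydrofuran ring that carries the 3,5-dihydroxyphenyl group (second ring) back to an ArO–CH2Ar ether and a diaryl carbene at C3. Then cut the carbene carbon from C3a (aryllithium + nitrile). Repeat both cuts for the first dihydrofuran ring (aryllithium + aldehyde), and last cut the stilbene C=C (Horner–Wadsworth–Emmons).
2. Forward: one building block, aldehyde 5, is used twice, as the stilbene-bearing resorcinol and as the central resorcinol. The order is stilbene, diaryl ketone hydrazone, first dihydrofuran ring, Br/Li exchange with nitrile addition and hydrazone formation, second dihydrofuran ring, global deprotection.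
3. Enabling feature: in the second ring, C2 is a benzylic CH bonded to the ring oxygen O1 and lies 1,5 to C3, and C3 carries two aryl groups. C3 can therefore be a donor/donor carbene and C2–H an α-oxy benzylic C–H bond. C3a lies between two oxygen-bearing carbons (C7a–O1 and C4–OH), so two identical ortho benzyl ethers are equivalent and the unused one ends as the C4 hydroxyl.
4. Stereochemistry: C3 of each ring comes from the same chiral Rh(II) carboxylate (catalyst control, rings formed 2,3-cis). C2 of both rings is relayed to trans in the last step by reversible ionisation of the O1–C2 bonds. The E-alkene comes from the Horner–Wadsworth–Emmons reaction.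

Key step: step 12

Notation: PBB = 4-(benzyloxy)benzyl; OPBB = [4-(benzyloxy)benzyl]oxy; Bn = benzyl. Primed locants refer to the second dihydrobenzofuran.

The sense of induction of Rh2(PTAD)4 is to be established on the first run. "Rh2(PTAD)4" stands for the catalyst antipode that sets C3 as S, and both insertions need the same antipode because the two rings have the same absolute sense.

**Route**

Step 1
Reactants: 1 methyl 4-bromo-3,5-dihydroxybenzoate; 2 4-(benzyloxy)benzyl chloride (2.2 equiv)
Product: 3 methyl 4-bromo-3,5-bis{[4-(benzyloxy)benzyl]oxy}benzoate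
Conditions: K2CO3, KI (cat.), DMF, 60 °C
Reagents that add atoms: none
Why: Williamson ether synthesis; both phenoxides flanking the bromine should be O-alkylated by the activated benzylic chloride.

Step 2
Reactants: 3 methyl 4-bromo-3,5-bis(OPBB)benzoate
Product: 4 [4-bromo-3,5-bis(OPBB)phenyl]methanol
Conditions: DIBAL-H (2.5 equiv), CH2Cl2, −78 → 0 °C; Rochelle salt work-up
Reagents that add atoms: none
Why: DIBAL-H reduction of an aryl ester to the benzylic alcohol; the aryl bromide and the benzyl ethers are inert to the hydride.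

Step 3
Reactants: 4 [4-bromo-3,5-bis(OPBB)phenyl]methanol
Product: 5 4-bromo-3,5-bis(OPBB)benzaldehyde
Conditions: activated MnO2 (10 equiv), CH2Cl2, rt
Reagents that add atoms: none
Why: MnO2 oxidation of a benzylic alcohol, which should stop at the aldehyde.

Step 4
Reactants: 2 4-(benzyloxy)benzyl chloride
Product: 6 diethyl [4-(benzyloxy)benzyl]phosphonate
Conditions: P(OEt)3 (1.5 equiv), neat, 150 °C
Reagents that add atoms: triethyl phosphite, CCOP(OCC)OCC
Why: Michaelis–Arbuzov reaction of a benzylic chloride; the phosphonium intermediate is dealkylated by chloride.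

Step 5
Reactants: 5 4-bromo-3,5-bis(OPBB)benzaldehyde; 6 diethyl [4-(benzyloxy)benzyl]phosphonate
Product: 7 (E)-2-bromo-1,3-bis(OPBB)-5-[2-(4-benzyloxyphenyl)ethenyl]benzene
Conditions: NaH, THF, 0 °C → rt
Reagents that add atoms: none
Why: Horner–Wadsworth–Emmons olefination of a non-enolisable aryl aldehyde with a benzylphosphonate anion, which should give the E-stilbene.

Step 6
Reactants: 7 (E)-stilbene bromide; 5 4-bromo-3,5-bis(OPBB)benzaldehyde
Product: 9 racemic [2,6-bis(OPBB)-4-((E)-4-benzyloxystyryl)phenyl][4-bromo-3,5-bis(OPBB)phenyl]methanol, via aryllithium 8 (not isolated)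
Conditions: n-BuLi (1.05 equiv), THF, −78 °C; then 5, −78 → −20 °C; H2O
Reagents that add atoms: none
Why: Br/Li exchange between the two alkoxy groups is faster than any deprotonation at −78 °C, and 1,2-addition of the aryllithium to the aldehyde is faster than exchange with its aryl bromide; the carbinol centre is removed in step 7.

Step 7
Reactants: 9 diaryl carbinol
Product: 10 [2,6-bis(OPBB)-4-((E)-4-benzyloxystyryl)phenyl][4-bromo-3,5-bis(OPBB)phenyl]methanone
Conditions: Dess–Martin periodinane (1.3 equiv), NaHCO3, CH2Cl2, 0 °C → rt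
Reagents that add atoms: none
Why: Dess–Martin oxidation of a hindered benzhydrol under buffered conditions, so that the electron-rich carbinol is not ionised by acid.

Step 8
Reactants: 10 diaryl ketone
Product: 11 hydrazone of 10
Conditions: N2H4·H2O (20 equiv), AcOH (cat.), n-BuOH, 110 °C, argon
Reagents that add atoms: hydrazine, NN
Why: hydrazone condensation, forced by excess hydrazine and heat because one aryl group is di-ortho-substituted; air is excluded so that no diimide forms to reduce the stilbene.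

Step 9
Reactants: 11 hydrazone
Product: 13 (2R,3S)-cis-4-OPBB-2-(4-benzyloxyphenyl)-3-[4-bromo-3,5-bis(OPBB)phenyl]-6-[(E)-4-benzyloxystyryl]-2,3-dihydro-1-benzofuran, via diaryldiazomethane 12 (not isolated)
Conditions: MnO2, CH2Cl2, 0 °C, filtration; Rh2(PTAD)4 (1 mol %; antipode chosen for the 3S product), CH2Cl2, 0 °C → rt
Reagents that add atoms: none
Why: same reaction type as step 12 (hydrazone oxidation to the diaryldiazomethane, then Rh(II)-catalysed enantioselective 1,5-C–H insertion of the donor/donor carbene into an ArO–CH2Ar bond): the catalyst sets C3 as S, the insertion geometry gives the 2,3-cis ring, the two ortho PBB ethers are equivalent and the meta PBB ethers of the bromoaryl ring cannot be reached.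

Step 10
Reactants: 14 3,5-dihydroxybenzonitrile
Product: 15 3,5-bis(benzyloxy)benzonitrile
Conditions: BnBr (2.2 equiv), K2CO3, DMF, rt
Reagents that add atoms: benzyl bromide, BrCc1ccccc1
Why: Williamson ether synthesis on both phenols.

Step 11
Reactants: 13 bromo-dihydrobenzofuran; 15 3,5-bis(benzyloxy)benzonitrile
Product: 18 (2R,3S)-cis-3-{4-[(3,5-bis(benzyloxy)phenyl)(hydrazinylidene)methyl]-3,5-bis(OPBB)phenyl}-4-OPBB-2-(4-benzyloxyphenyl)-6-[(E)-4-benzyloxystyryl]-2,3-dihydro-1-benzofuran, via aryllithium 16 (not isolated), via N-H ketimine 17 (not isolated)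
Conditions: n-BuLi, THF, −78 °C; 15, −78 → 0 °C; AcOH; then N2H4·H2O, EtOH, 60 °C
Reagents that add atoms: hydrazine, NN
Why: Br/Li exchange, then addition of the aryllithium to the nitrile, which stops at the N-lithio ketimine, then transimination of the N–H ketimine with hydrazine; this gives the hydrazone without a condensation at a di-ortho-substituted ketone.

Step 12
Reactants: 18 hydrazone
Product: 20 (2R,3S,2'R,3'S)-cis,cis fully protected trimer [first ring as in 13; its C3 bonded to C6' of the second ring: 4'-OPBB-2'-(4-benzyloxyphenyl)-3'-(3,5-bis(benzyloxy)phenyl)-2',3'-dihydro-1-benzofuran], via diaryldiazomethane 19 (not isolated)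
Conditions: MnO2, CH2Cl2, 0 °C, filtration; Rh2(PTAD)4 (2 mol %; antipode chosen for the 3'S product), CH2Cl2, 0 °C → rt
Reagents that add atoms: none
Why: MnO2 dehydrogenates the hydrazone to the diaryldiazomethane 19, which loses N2 at the chiral dirhodium tetracarboxylate to give a donor/donor Rh carbene centred on the future C3'; the carbene inserts into an ArO–CH2 benzylic C–H bond five atoms away through a three-centre, hydride-transfer-like transition state and so forms the C2'–C3' bond. The closest known reaction type is the enantioselective intramolecular C–H insertion of donor/donor rhodium carbenes into benzyl aryl ethers, which gives cis-2,3-diaryl-2,3-dihydrobenzofurans. The dihydrofuran ring closes in the 1,5-C–H insertion mode (five-membered transition state; O1', C7a' and C3a' are already in place). C3' is set by the catalyst, whose chiral carboxylate pocket decides which face of the carbene receives the C–H bond and overrides the remote centres of the first ring; C2' follows from the insertion geometry, which places the two aryl groups cis, and is corrected in step 13. The step needs site selectivity for this C–H bond over azine formation, cyclopropanation of the stilbene and the other ether C–H bonds; this is secured by the 1,5 distance, by the double activation of the C–H bond (α-oxygen and p-alkoxyaryl) and by the two ortho substituents that shield the diazo carbon from bimolecular reactions. The two ortho PBB ethers are interchanged by rotation about the aryl–carbene bond, so either gives the same product and the unused one is the protected C4' hydroxyl.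

Step 13
Reactants: 20 protected cis,cis trimer
Product: 21 (2S,3S)-3-[(2S,3S)-3-(3,5-dihydroxyphenyl)-4-hydroxy-2-(4-hydroxyphenyl)-2,3-dihydro-1-benzofuran-6-yl]-2-(4-hydroxyphenyl)-6-[(E)-2-(4-hydroxyphenyl)ethenyl]-2,3-dihydro-1-benzofuran-4-ol
Conditions: BCl3 (30 equiv), C6HMe5 (30 equiv), CH2Cl2, −78 → 0 °C; MeOH quench
Reagents that add atoms: none
Why: BCl3 with pentamethylbenzene as a non-basic cation scavenger cleaves aryl benzyl and aryl 4-oxybenzyl ethers by Lewis-acid-assisted C–O ionisation and Friedel–Crafts capture of the benzyl cations without touching the stilbene, and the same Lewis acid should reversibly ionise the two cyclic O1–C2 benzylic ether bonds, so that re-closure relays the fixed C3 centres to C2 and both rings settle in the favoured 2,3-trans form (acid-mediated cis-to-trans equilibration of 2-aryl-2,3-dihydrobenzofurans; C2 goes from R to S in each ring).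

**Compound list**

1 | methyl 4-bromo-3,5-dihydroxybenzoate | COC(=O)c1cc(O)c(Br)c(O)c1 | starting material
2 | 4-(benzyloxy)benzyl chloride | ClCc1ccc(OCc2ccccc2)cc1 | starting material
3 | methyl 4-bromo-3,5-bis{[4-(benzyloxy)benzyl]oxy}benzoate | COC(=O)c1cc(OCc2ccc(OCc3ccccc3)cc2)c(Br)c(OCc2ccc(OCc3ccccc3)cc2)c1 | intermediate
4 | [4-bromo-3,5-bis(OPBB)phenyl]methanol | OCc1cc(OCc2ccc(OCc3ccccc3)cc2)c(Br)c(OCc2ccc(OCc3ccccc3)cc2)c1 | intermediate
5 | 4-bromo-3,5-bis(OPBB)benzaldehyde | O=Cc1cc(OCc2ccc(OCc3ccccc3)cc2)c(Br)c(OCc2ccc(OCc3ccccc3)cc2)c1 | intermediate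
6 | diethyl [4-(benzyloxy)benzyl]phosphonate | CCOP(=O)(Cc1ccc(OCc2ccccc2)cc1)OCC | intermediate
7 | (E)-2-bromo-1,3-bis(OPBB)-5-[2-(4-benzyloxyphenyl)ethenyl]benzene | Brc1c(OCc2ccc(OCc3ccccc3)cc2)cc(/C=C/c2ccc(OCc3ccccc3)cc2)cc1OCc1ccc(OCc2ccccc2)cc1 | intermediate
8 | aryllithium from 7 (formed in situ) | [Li]c1c(OCc2ccc(OCc3ccccc3)cc2)cc(/C=C/c2ccc(OCc3ccccc3)cc2)cc1OCc1ccc(OCc2ccccc2)cc1 | intermediate
9 | racemic [2,6-bis(OPBB)-4-((E)-4-benzyloxystyryl)phenyl][4-bromo-3,5-bis(OPBB)phenyl]methanol | OC(c1c(OCc2ccc(OCc3ccccc3)cc2)cc(/C=C/c2ccc(OCc3ccccc3)cc2)cc1OCc1ccc(OCc2ccccc2)cc1)c1cc(OCc2ccc(OCc3ccccc3)cc2)c(Br)c(OCc2ccc(OCc3ccccc3)cc2)c1 | intermediate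
10 | [2,6-bis(OPBB)-4-((E)-4-benzyloxystyryl)phenyl][4-bromo-3,5-bis(OPBB)phenyl]methanone | O=C(c1c(OCc2ccc(OCc3ccccc3)cc2)cc(/C=C/c2ccc(OCc3ccccc3)cc2)cc1OCc1ccc(OCc2ccccc2)cc1)c1cc(OCc2ccc(OCc3ccccc3)cc2)c(Br)c(OCc2ccc(OCc3ccccc3)cc2)c1 | intermediate
11 | hydrazone of ketone 10 | NN=C(c1c(OCc2ccc(OCc3ccccc3)cc2)cc(/C=C/c2ccc(OCc3ccccc3)cc2)cc1OCc1ccc(OCc2ccccc2)cc1)c1cc(OCc2ccc(OCc3ccccc3)cc2)c(Br)c(OCc2ccc(OCc3ccccc3)cc2)c1 | intermediate
12 | diaryldiazomethane from 11 (formed in situ) | [N-]=[N+]=C(c1c(OCc2ccc(OCc3ccccc3)cc2)cc(/C=C/c2ccc(OCc3ccccc3)cc2)cc1OCc1ccc(OCc2ccccc2)cc1)c1cc(OCc2ccc(OCc3ccccc3)cc2)c(Br)c(OCc2ccc(OCc3ccccc3)cc2)c1 | intermediate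
13 | (2R,3S)-cis-4-OPBB-2-(4-benzyloxyphenyl)-3-[4-bromo-3,5-bis(OPBB)phenyl]-6-[(E)-4-benzyloxystyryl]-2,3-dihydro-1-benzofuran | O(Cc1ccccc1)c1ccc(/C=C/c2cc(OCc4ccc(OCc5ccccc5)cc4)c3c(c2)O[C@@H](c2ccc(OCc4ccccc4)cc2)[C@H]3c2cc(OCc4ccc(OCc5ccccc5)cc4)c(Br)c(OCc4ccc(OCc5ccccc5)cc4)c2)cc1 | intermediate
14 | 3,5-dihydroxybenzonitrile | N#Cc1cc(O)cc(O)c1 | starting material
15 | 3,5-bis(benzyloxy)benzonitrile | N#Cc1cc(OCc2ccccc2)cc(OCc2ccccc2)c1 | intermediate
16 | aryllithium from 13 (formed in situ; Li in place of Br) | O(Cc1ccccc1)c1ccc(/C=C/c2cc(OCc4ccc(OCc5ccccc5)cc4)c3c(c2)O[C@@H](c2ccc(OCc4ccccc4)cc2)[C@H]3c2cc(OCc4ccc(OCc5ccccc5)cc4)c([Li])c(OCc4ccc(OCc5ccccc5)cc4)c2)cc1 | intermediate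
17 | N–H ketimine (formed in situ): 13 with C(=NH)[3,5-bis(benzyloxy)phenyl] in place of Br | O(Cc1ccccc1)c1ccc(/C=C/c2cc(OCc4ccc(OCc5ccccc5)cc4)c3c(c2)O[C@@H](c2ccc(OCc4ccccc4)cc2)[C@H]3c2cc(OCc4ccc(OCc5ccccc5)cc4)c(C(=N)c4cc(OCc5ccccc5)cc(OCc5ccccc5)c4)c(OCc4ccc(OCc5ccccc5)cc4)c2)cc1 | intermediate
18 | hydrazone: 13 with C(=NNH2)[3,5-bis(benzyloxy)phenyl] in place of Br, (2R,3S)-cis | O(Cc1ccccc1)c1ccc(/C=C/c2cc(OCc4ccc(OCc5ccccc5)cc4)c3c(c2)O[C@@H](c2ccc(OCc4ccccc4)cc2)[C@H]3c2cc(OCc4ccc(OCc5ccccc5)cc4)c(C(=NN)c4cc(OCc5ccccc5)cc(OCc5ccccc5)c4)c(OCc4ccc(OCc5ccccc5)cc4)c2)cc1 | intermediate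
19 | diaryldiazomethane from 18 (formed in situ) | O(Cc1ccccc1)c1ccc(/C=C/c2cc(OCc4ccc(OCc5ccccc5)cc4)c3c(c2)O[C@@H](c2ccc(OCc4ccccc4)cc2)[C@H]3c2cc(OCc4ccc(OCc5ccccc5)cc4)c(C(=[N+]=[N-])c4cc(OCc5ccccc5)cc(OCc5ccccc5)c4)c(OCc4ccc(OCc5ccccc5)cc4)c2)cc1 | intermediate
20 | (2R,3S,2'R,3'S)-cis,cis fully protected trimer (five OBn, two OPBB) | O(Cc1ccccc1)c1ccc(/C=C/c2cc(OCc4ccc(OCc5ccccc5)cc4)c3c(c2)O[C@@H](c2ccc(OCc4ccccc4)cc2)[C@H]3c2cc(OCc4ccc(OCc5ccccc5)cc4)c3c(c2)O[C@@H](c2ccc(OCc4ccccc4)cc2)[C@H]3c2cc(OCc4ccccc4)cc(OCc4ccccc4)c2)cc1 | intermediate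
21 | (2S,3S)-3-[(2S,3S)-3-(3,5-dihydroxyphenyl)-4-hydroxy-2-(4-hydroxyphenyl)-2,3-dihydro-1-benzofuran-6-yl]-2-(4-hydroxyphenyl)-6-[(E)-2-(4-hydroxyphenyl)ethenyl]-2,3-dihydro-1-benzofuran-4-ol | Oc1ccc(/C=C/c2cc(O)c3c(c2)O[C@H](c2ccc(O)cc2)[C@H]3c2cc(O)c3c(c2)O[C@H](c2ccc(O)cc2)[C@H]3c2cc(O)cc(O)c2)cc1 | target

**Step count and risks**

Total step count: 13. Longest linear sequence: 11 steps (1 → 3 → 4 → 5 → 7 → 9 → 10 → 11 → 13 → 18 → 20 → 21, i.e. steps 1, 2, 3, 5, 6, 7, 8, 9, 11, 12, 13).

Steps most likely to fail: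

1. Step 12. The diazo compound may be lost to azine formation, carbene formation at the di-ortho-substituted carbon may be slow, or the catalyst may control the carbene face poorly this late in the route. The fallback closes the ring by carbanion chemistry and gives up catalyst control. It sets out from 17, which is made as in step 11 but hydrolysed (aqueous oxalic acid, THF, 40 °C) instead of transiminated, to give the diaryl ketone F1. LiTMP (THF, −78 → 0 °C) deprotonates one ArO–CH2Ar group next to the carbonyl, and the α-aryloxybenzyl anion adds to the ketone (intramolecular aldol-type 5-exo-trig closure) to give the 3'-hydroxy-2',3'-dihydrobenzofuran F2 as a mixture at C2' and C3'. Ionic deoxygenation (Et3SiH, BF3·OEt2, CH2Cl2, −78 °C) through the tertiary diaryl cation, with hydride delivered anti to the 2'-aryl group, should give the cis ring as two diastereomers that differ in the absolute sense of the second ring. These are separated by preparative HPLC, and the route is rejoined at 20.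

2. Step 13. The ring-opened benzylic cations may be captured by the scavenger or by the resorcinol rings, or equilibration at C2 may be incomplete. The fallback separates deprotection from epimerisation. It sets out from 20: BCl3/C6HMe5 is applied at −78 °C only and quenched cold with MeOH, which should leave the ring C–O bonds intact and give the cis,cis heptaphenol F3. The free polyphenol is then equilibrated without scavenger by dilute Brønsted acid (HCl, MeOH–THF, 40 °C), where each O1–C2 bond opens through the p-quinone methide of the free 4-hydroxyphenyl group and can only re-close. The route is rejoined at 21.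

3. Step 8. Condensation at the di-ortho-substituted carbonyl may be sluggish, and hydrazine with traces of air may reduce the stilbene through diimide. The fallback makes the hydrazone through a ketimine. It sets out from 5, which is converted by I2 and aqueous NH3 in THF into the nitrile F4. The aryllithium 8 from 7 (n-BuLi, −78 °C) is transmetalated with MgBr2·OEt2, to suppress exchange with the aryl bromide of F4, and added to F4 under CuBr·SMe2 catalysis; a methanol quench gives the N–H ketimine F5. Transimination with N2H4·H2O and AcOH in EtOH at 60 °C rejoins the route at 11.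

**Further compounds**

F1 | step 12 | diaryl ketone corresponding to ketimine 17 [C(=O) in place of C(=NH)] | O(Cc1ccccc1)c1ccc(/C=C/c2cc(OCc4ccc(OCc5ccccc5)cc4)c3c(c2)O[C@@H](c2ccc(OCc4ccccc4)cc2)[C@H]3c2cc(OCc4ccc(OCc5ccccc5)cc4)c(C(=O)c4cc(OCc5ccccc5)cc(OCc5ccccc5)c4)c(OCc4ccc(OCc5ccccc5)cc4)c2)cc1
F2 | step 12 | 3'-hydroxy analogue of 20 (mixture at C2' and C3') | O(Cc1ccccc1)c1ccc(/C=C/c2cc(OCc4ccc(OCc5ccccc5)cc4)c3c(c2)O[C@@H](c2ccc(OCc4ccccc4)cc2)[C@H]3c2cc(OCc4ccc(OCc5ccccc5)cc4)c3c(c2)OC(c2ccc(OCc4ccccc4)cc2)C3(O)c2cc(OCc4ccccc4)cc(OCc4ccccc4)c2)cc1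
F3 | step 13 | (2R,3S,2'R,3'S)-cis,cis isomer of 21 | Oc1ccc(/C=C/c2cc(O)c3c(c2)O[C@@H](c2ccc(O)cc2)[C@H]3c2cc(O)c3c(c2)O[C@@H](c2ccc(O)cc2)[C@H]3c2cc(O)cc(O)c2)cc1
F4 | step 8 | 4-bromo-3,5-bis{[4-(benzyloxy)benzyl]oxy}benzonitrile | N#Cc1cc(OCc2ccc(OCc3ccccc3)cc2)c(Br)c(OCc2ccc(OCc3ccccc3)cc2)c1
F5 | step 8 | N–H ketimine corresponding to ketone 10 | N=C(c1c(OCc2ccc(OCc3ccccc3)cc2)cc(/C=C/c2ccc(OCc3ccccc3)cc2)cc1OCc1ccc(OCc2ccccc2)cc1)c1cc(OCc2ccc(OCc3ccccc3)cc2)c(Br)c(OCc2ccc(OCc3ccccc3)cc2)c1
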